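**Retrosynthetic overview** (germacrane numbering: carbocycle C1–C10, lactone carbons C11–C13, C14 = CH2OAc, C15 = CH3)
1. The 8β-methacrylate is cut back to the 8α-carbinol; the ester is put on last with inversion (Mitsunobu).
2. Key disconnection C7–C8: O8 is homoallylic to the exocyclic C11=C13 bond of the α-methylene-γ-butyrolactone, and C7 is shared by the lactone and the ten-membered ring. The C1–C10 carbocycle therefore opens by a retro chromium allylation to an acyclic aldehyde (C8) carrying a 3-(bromomethyl)butenolide; the forward step closes the ring, sets C7 and C8 and unveils the methylene.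
3. The acyclic precursor: butenolide by ring-closing metathesis of a 2-(bromomethyl)acrylate (C6 from a catalytic asymmetric vinylation); oxirane by Sharpless epoxidation of a (Z)-allylic alcohol made by Still–Gennari olefination; C1–C6 from geraniol by oxidative cleavage of its terminal isopropylidene.
4. Ring order: oxirane (step 7), butenolide (step 13), ten-membered carbocycle last (step 16).

Key step: step 16

Remark: the carbinol formed in the ring closure is taken to be the anti (8α) epimer that the chair transition state predicts, so the last step is an inverting esterification.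

**Step 1**
Reactants: 1 methyl 2-[bis(2,2,2-trifluoroethoxy)phosphoryl]acetate; 2 tert-butyl(2-iodoethoxy)dimethylsilane
Product: 3 methyl 2-[bis(2,2,2-trifluoroethoxy)phosphoryl]-4-[(tert-butyldimethylsilyl)oxy]butanoate (racemic)
Conditions: NaH, DMF, 0 °C → rt (slight excess of 1)
Reagents that add atoms: none
Why: SN2 C-alkylation of the sodium phosphonoacetate enolate by the primary iodide should give the α-substituted Still–Gennari reagent; its new stereocentre is lost in step 5.

**Step 2**
Reactants: 4 geraniol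
Product: 5 geranyl 4-methoxybenzyl ether
Conditions: NaH, 4-methoxybenzyl chloride, Bu4NI (cat.), THF/DMF, 0 °C → rt
Reagents that add atoms: 4-methoxybenzyl chloride, COc1ccc(CCl)cc1
Why: Williamson ether synthesis protects the allylic alcohol as an ether that survives hydride, titanium and acylation chemistry and is later removed oxidatively.

**Step 3**
Reactants: 5 geranyl 4-methoxybenzyl ether
Product: 6 2,2-dimethyl-3-{(3E)-5-[(4-methoxybenzyl)oxy]-3-methylpent-3-en-1-yl}oxirane (racemic)
Conditions: mCPBA (1.0 equiv), CH2Cl2, −20 → 0 °C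
Reagents that add atoms: 3-chloroperbenzoic acid, OOC(=O)c1cccc(Cl)c1
Why: Prilezhaev epoxidation should select the electron-rich terminal trisubstituted alkene over the one deactivated by the allylic ether oxygen; the racemic stereocentre is excised in step 4.

**Step 4**
Reactants: 6 the epoxide
Product: 8 (4E)-6-[(4-methoxybenzyl)oxy]-4-methylhex-4-enal, via vicinal diol 7 (not isolated)
Conditions: H5IO6, THF/H2O, 0 °C
Reagents that add atoms: none
Why: Acid-mediated epoxide hydrolysis (water opens at the tertiary carbon) followed by Malaprade glycol cleavage gives the aldehyde and acetone; the aldehyde oxygen is the former epoxide oxygen and the E-alkene is untouched.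

**Step 5**
Reactants: 8 the aldehyde; 3 the phosphonate
Product: 9 methyl (2Z,6E)-2-{2-[(tert-butyldimethylsilyl)oxy]ethyl}-8-[(4-methoxybenzyl)oxy]-6-methylocta-2,6-dienoate
Conditions: KN(SiMe3)2, 18-crown-6, THF, −78 °C
Reagents that add atoms: none
Why: Still–Gennari Horner–Wadsworth–Emmons olefination with the electron-poor bis(trifluoroethyl) phosphonate and a dissociated potassium counter-ion eliminates under kinetic control to the (Z)-enoate, which places the future C14 cis to the C2 chain.

**Step 6**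
Reactants: 9 the (Z)-enoate
Product: 10 (2Z,6E)-2-{2-[(tert-butyldimethylsilyl)oxy]ethyl}-8-[(4-methoxybenzyl)oxy]-6-methylocta-2,6-dien-1-ol
Conditions: iBu2AlH (2.3 equiv), CH2Cl2, −78 °C
Reagents that add atoms: none
Why: 1,2-Reduction of the conjugated ester by iBu2AlH gives the allylic alcohol without changing either alkene geometry.

**Step 7**
Reactants: 10 the (Z)-allylic alcohol
Product: 11 [(2S,3R)-2-{2-[(tert-butyldimethylsilyl)oxy]ethyl}-3-{(3E)-5-[(4-methoxybenzyl)oxy]-3-methylpent-3-en-1-yl}oxiran-2-yl]methanol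
Conditions: Ti(OiPr)4 (10 mol %), L-(+)-diethyl tartrate (12 mol %), tBuOOH, 4 Å MS, CH2Cl2, −20 °C
Reagents that add atoms: tert-butyl hydroperoxide, CC(C)(C)OO
Why: Sharpless asymmetric epoxidation reacts only at the alkene bearing the free allylic hydroxyl; syn oxygen transfer keeps C14 cis to C2, and L-(+)-tartrate sets C10 (S) and C1 (R), the same enantiofacial sense that converts (E)-hex-2-en-1-ol into its (2S,3S)-epoxide.

**Step 8**
Reactants: 11 the epoxy alcohol
Product: 12 [(2S,3R)-2-{2-[(tert-butyldimethylsilyl)oxy]ethyl}-3-{(3E)-5-[(4-methoxybenzyl)oxy]-3-methylpent-3-en-1-yl}oxiran-2-yl]methyl acetate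
Conditions: Ac2O, pyridine, DMAP (cat.), CH2Cl2, 0 °C → rt
Reagents that add atoms: acetic anhydride, CC(=O)OC(C)=O
Why: DMAP-catalysed acylation installs the C14 acetate of the target early, so no extra protecting group is needed at this oxygen.

**Step 9**
Reactants: 12 the acetate
Product: 13 [(2S,3R)-2-{2-[(tert-butyldimethylsilyl)oxy]ethyl}-3-[(3E)-5-hydroxy-3-methylpent-3-en-1-yl]oxiran-2-yl]methyl acetate
Conditions: DDQ, CH2Cl2/pH 7 buffer, 0 °C
Reagents that add atoms: none
Why: Oxidative cleavage of the 4-methoxybenzyl ether by DDQ (benzylic hydride abstraction, then hydrolysis of the oxocarbenium ion) is neutral and leaves silyl ether, acetate and oxirane intact.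

**Step 10**
Reactants: 13 the allylic alcohol
Product: 14 [(2S,3R)-2-{2-[(tert-butyldimethylsilyl)oxy]ethyl}-3-[(3E)-3-methyl-5-oxopent-3-en-1-yl]oxiran-2-yl]methyl acetate
Conditions: MnO2 (excess), CH2Cl2, rt
Reagents that add atoms: none
Why: MnO2 oxidation is selective for the allylic alcohol and should give the (E)-enal without isomerisation.

**Step 11**
Reactants: 14 the enal
Product: 15 [(2S,3R)-2-{2-[(tert-butyldimethylsilyl)oxy]ethyl}-3-[(3E,5S)-5-hydroxy-3-methylhepta-3,6-dien-1-yl]oxiran-2-yl]methyl acetate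
Conditions: Zn(CH=CH2)2, (−)-3-exo-(dimethylamino)isoborneol (10 mol %), toluene/Et2O, 0 °C
Reagents that add atoms: divinylzinc, C=C[Zn]C=C
Why: Amino-alcohol-catalysed enantioselective alkenylzinc 1,2-addition; the (−)-ligand delivers the vinyl group to the Si face of the aldehyde under catalyst control (the oxirane stereocentres are remote), giving the (5S)-carbinol that becomes C6 (R) of the target; the organozinc does not touch acetate or oxirane.

**Step 12**
Reactants: 15 the vinyl carbinol; 16 2-(bromomethyl)prop-2-enoic acid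
Product: 17 (3S,4E)-7-[(2R,3S)-3-(acetoxymethyl)-3-{2-[(tert-butyldimethylsilyl)oxy]ethyl}oxiran-2-yl]-5-methylhepta-1,4-dien-3-yl 2-(bromomethyl)prop-2-enoate
Conditions: DCC, DMAP (5 mol %), CH2Cl2, −20 → 0 °C
Reagents that add atoms: none
Why: Steglich esterification acylates the carbinol at oxygen, so C6 keeps its configuration; low temperature and low DMAP loading limit amine attack on the allylic bromide.

**Step 13**
Reactants: 17 the diene ester
Product: 18 [(2S,3R)-3-{(3E)-4-[(2R)-4-(bromomethyl)-5-oxo-2,5-dihydrofuran-2-yl]-3-methylbut-3-en-1-yl}-2-{2-[(tert-butyldimethylsilyl)oxy]ethyl}oxiran-2-yl]methyl acetate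
Conditions: second-generation Grubbs catalyst RuCl2(=CHPh)(H2IMes)(PCy3) (5 mol %), CH2Cl2, 40 °C, 5 mM
Reagents that add atoms: none
Why: Ring-closing metathesis: the ruthenium alkylidene loads on the monosubstituted vinyl group and closes onto the 1,1-disubstituted acrylate to give the five-membered butenolide with loss of ethene; the trisubstituted C4=C5 alkene is inert and C6 is not touched.

**Step 14**
Reactants: 18 the silyl ether
Product: 19 [(2S,3R)-3-{(3E)-4-[(2R)-4-(bromomethyl)-5-oxo-2,5-dihydrofuran-2-yl]-3-methylbut-3-en-1-yl}-2-(2-hydroxyethyl)oxiran-2-yl]methyl acetate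
Conditions: Et3N·3HF, MeCN/THF, rt
Reagents that add atoms: none
Why: Fluoride-driven Si–O cleavage of the primary silyl ether by the mildly acidic Et3N·3HF, which contains neither free amine nor naked fluoride and should therefore spare the allylic bromide, the acetate and the oxirane.

**Step 15**
Reactants: 19 the primary alcohol
Product: 20 [(2S,3R)-3-{(3E)-4-[(2R)-4-(bromomethyl)-5-oxo-2,5-dihydrofuran-2-yl]-3-methylbut-3-en-1-yl}-2-(2-oxoethyl)oxiran-2-yl]methyl acetate
Conditions: Dess–Martin periodinane, NaHCO3, CH2Cl2, 0 °C; crude aldehyde used at once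
Reagents that add atoms: none
Why: Dess–Martin oxidation under bicarbonate buffer stops at the aldehyde and avoids base that would open the β,γ-epoxy aldehyde or deprotonate the γ-acidic butenolide.

**Step 16**
Reactants: 20 the bromo aldehyde
Product: 22 (1R,6R,7R,8S,10S)-14-acetoxy-1,10-epoxy-8α-hydroxygermacra-4E,11(13)-dien-12,6-olide, via allylchromium dichloride 21 (not isolated)
Conditions: CrCl2 (8 equiv), THF, rt, slow addition of 20 to 2 mM final concentration; pH 7 buffer work-up
Reagents that add atoms: none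
Why: Two equivalents of CrCl2 reduce the allylic C–Br bond to allylchromium dichloride 21, whose γ-carbon C7 (the butenolide β-carbon) adds to the C8 aldehyde through a six-membered chair transition state and moves the double bond out of the ring to C11=C13; the closest known reaction type is the Nozaki–Hiyama 2-(alkoxycarbonyl)allylation of aldehydes by 3-(bromomethyl)furan-2(5H)-ones, together with the intramolecular chromium allylations that close germacranolide rings. The ten-membered carbocycle closes by 10-exo-trig attack on the carbonyl, helped at high dilution by three rigid elements in the tether (E-C4=C5, the oxirane, the planar butenolide). C7 is set by C6: the C5 chain occupies one butenolide face and A(1,3) strain with C15 keeps C6–H in the alkene plane, so C8 should bond anti to C5 and give the trans-fused lactone with a staggered C5–C6–C7–C8 torsion, not the nearly eclipsed one a cis fusion needs. C8 is set by the transition state: C6 is trans to the CH2Cr carbon (E-type allyl unit) and the C9 tether equatorial, which leads to the anti, 8α-carbinol with H7 and H8 antiperiplanar, the crown conformer of the product. The step needs γ-selectivity (SE2' mode, intrinsic to allylchromium), chemoselectivity for the aldehyde over acetate, lactone and oxirane (trivalent allylchromium reagents do not add to esters or open epoxides) and ring closure over oligomerisation (slow addition).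

**Step 17**
Reactants: 22 the 8α-carbinol; 23 methacrylic acid
Product: 24 (1R,6R,7R,8R,10S)-14-acetoxy-1,10-epoxy-8β-(methacryloyloxy)germacra-4E,11(13)-dien-12,6-olide (CNP0150481.3)
Conditions: PPh3, DIAD (betaine preformed), THF, 0 °C → rt
Reagents that add atoms: none
Why: Mitsunobu esterification: methacrylate displaces the equatorial 8α-alkoxyphosphonium ion by SN2 with inversion, giving the 8β-ester (C8 R); the neutral conditions spare the methylene lactone, oxirane and acetate.

**Compound list**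
1 | methyl 2-[bis(2,2,2-trifluoroethoxy)phosphoryl]acetate | COC(=O)CP(=O)(OCC(F)(F)F)OCC(F)(F)F | starting material
2 | tert-butyl(2-iodoethoxy)dimethylsilane | CC(C)(C)[Si](C)(C)OCCI | starting material
3 | methyl 2-[bis(2,2,2-trifluoroethoxy)phosphoryl]-4-[(tert-butyldimethylsilyl)oxy]butanoate (racemic) | COC(=O)C(CCO[Si](C)(C)C(C)(C)C)P(=O)(OCC(F)(F)F)OCC(F)(F)F | intermediate
4 | geraniol, (2E)-3,7-dimethylocta-2,6-dien-1-ol | CC(C)=CCC/C(C)=C/CO | starting material
5 | geranyl 4-methoxybenzyl ether | CC(C)=CCC/C(C)=C/COCc1ccc(OC)cc1 | intermediate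
6 | 2,2-dimethyl-3-{(3E)-5-[(4-methoxybenzyl)oxy]-3-methylpent-3-en-1-yl}oxirane (racemic) | CC1(C)OC1CC/C(C)=C/COCc1ccc(OC)cc1 | intermediate
7 | (6E)-8-[(4-methoxybenzyl)oxy]-2,6-dimethyloct-6-ene-2,3-diol (racemic, not isolated) | CC(C)(O)C(O)CC/C(C)=C/COCc1ccc(OC)cc1 | intermediate
8 | (4E)-6-[(4-methoxybenzyl)oxy]-4-methylhex-4-enal | O=CCC/C(C)=C/COCc1ccc(OC)cc1 | intermediate
9 | methyl (2Z,6E)-2-{2-[(tert-butyldimethylsilyl)oxy]ethyl}-8-[(4-methoxybenzyl)oxy]-6-methylocta-2,6-dienoate | COC(=O)/C(CCO[Si](C)(C)C(C)(C)C)=C\CC/C(C)=C/COCc1ccc(OC)cc1 | intermediate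
10 | (2Z,6E)-2-{2-[(tert-butyldimethylsilyl)oxy]ethyl}-8-[(4-methoxybenzyl)oxy]-6-methylocta-2,6-dien-1-ol | OC/C(CCO[Si](C)(C)C(C)(C)C)=C\CC/C(C)=C/COCc1ccc(OC)cc1 | intermediate
11 | [(2S,3R)-2-{2-[(tert-butyldimethylsilyl)oxy]ethyl}-3-{(3E)-5-[(4-methoxybenzyl)oxy]-3-methylpent-3-en-1-yl}oxiran-2-yl]methanol | CC(C)(C)[Si](C)(C)OCC[C@@]1(CO)O[C@@H]1CC/C(C)=C/COCc1ccc(OC)cc1 | intermediate
12 | [(2S,3R)-2-{2-[(tert-butyldimethylsilyl)oxy]ethyl}-3-{(3E)-5-[(4-methoxybenzyl)oxy]-3-methylpent-3-en-1-yl}oxiran-2-yl]methyl acetate | CC(C)(C)[Si](C)(C)OCC[C@@]1(COC(C)=O)O[C@@H]1CC/C(C)=C/COCc1ccc(OC)cc1 | intermediate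
13 | [(2S,3R)-2-{2-[(tert-butyldimethylsilyl)oxy]ethyl}-3-[(3E)-5-hydroxy-3-methylpent-3-en-1-yl]oxiran-2-yl]methyl acetate | CC(C)(C)[Si](C)(C)OCC[C@@]1(COC(C)=O)O[C@@H]1CC/C(C)=C/CO | intermediate
14 | [(2S,3R)-2-{2-[(tert-butyldimethylsilyl)oxy]ethyl}-3-[(3E)-3-methyl-5-oxopent-3-en-1-yl]oxiran-2-yl]methyl acetate | CC(C)(C)[Si](C)(C)OCC[C@@]1(COC(C)=O)O[C@@H]1CC/C(C)=C/C=O | intermediate
15 | [(2S,3R)-2-{2-[(tert-butyldimethylsilyl)oxy]ethyl}-3-[(3E,5S)-5-hydroxy-3-methylhepta-3,6-dien-1-yl]oxiran-2-yl]methyl acetate | CC(C)(C)[Si](C)(C)OCC[C@@]1(COC(C)=O)O[C@@H]1CC/C(C)=C/[C@H](C=C)O | intermediate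
16 | 2-(bromomethyl)prop-2-enoic acid | C=C(CBr)C(=O)O | starting material
17 | (3S,4E)-7-[(2R,3S)-3-(acetoxymethyl)-3-{2-[(tert-butyldimethylsilyl)oxy]ethyl}oxiran-2-yl]-5-methylhepta-1,4-dien-3-yl 2-(bromomethyl)prop-2-enoate | CC(C)(C)[Si](C)(C)OCC[C@@]1(COC(C)=O)O[C@@H]1CC/C(C)=C/[C@H](C=C)OC(=O)C(=C)CBr | intermediate
18 | [(2S,3R)-3-{(3E)-4-[(2R)-4-(bromomethyl)-5-oxo-2,5-dihydrofuran-2-yl]-3-methylbut-3-en-1-yl}-2-{2-[(tert-butyldimethylsilyl)oxy]ethyl}oxiran-2-yl]methyl acetate | CC(C)(C)[Si](C)(C)OCC[C@@]1(COC(C)=O)O[C@@H]1CC/C(C)=C/[C@H]1OC(=O)C(CBr)=C1 | intermediate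
19 | [(2S,3R)-3-{(3E)-4-[(2R)-4-(bromomethyl)-5-oxo-2,5-dihydrofuran-2-yl]-3-methylbut-3-en-1-yl}-2-(2-hydroxyethyl)oxiran-2-yl]methyl acetate | OCC[C@@]1(COC(C)=O)O[C@@H]1CC/C(C)=C/[C@H]1OC(=O)C(CBr)=C1 | intermediate
20 | [(2S,3R)-3-{(3E)-4-[(2R)-4-(bromomethyl)-5-oxo-2,5-dihydrofuran-2-yl]-3-methylbut-3-en-1-yl}-2-(2-oxoethyl)oxiran-2-yl]methyl acetate | O=CC[C@@]1(COC(C)=O)O[C@@H]1CC/C(C)=C/[C@H]1OC(=O)C(CBr)=C1 | intermediate
21 | allylchromium dichloride of 20, [(2S,3R)-3-{(3E)-4-[(2R)-4-[(dichlorochromio)methyl]-5-oxo-2,5-dihydrofuran-2-yl]-3-methylbut-3-en-1-yl}-2-(2-oxoethyl)oxiran-2-yl]methyl acetate (not isolated) | O=CC[C@@]1(COC(C)=O)O[C@@H]1CC/C(C)=C/[C@H]1OC(=O)C(C[Cr](Cl)Cl)=C1 | intermediate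
22 | (1R,6R,7R,8S,10S)-14-acetoxy-1,10-epoxy-8α-hydroxygermacra-4E,11(13)-dien-12,6-olide | O[C@H]1C[C@@]2(COC(C)=O)O[C@@H]2CC/C(C)=C/[C@H]2OC(=O)C(=C)[C@@H]21 | intermediate
23 | methacrylic acid | C=C(C)C(=O)O | starting material
24 | (1R,6R,7R,8R,10S)-14-acetoxy-1,10-epoxy-8β-(methacryloyloxy)germacra-4E,11(13)-dien-12,6-olide | C=C(C)C(=O)O[C@@H]1C[C@@]2(COC(C)=O)O[C@@H]2CC/C(C)=C/[C@H]2OC(=O)C(=C)[C@@H]21 | target

**Step count**
Total: 17 steps. Longest linear sequence: 16 steps (geraniol 4 to 24, steps 2–17).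

**Steps most likely to fail**

Step 16 (ring closure). Oligomerisation may outrun cyclisation, the chromium salts may open or eliminate the β,γ-epoxy aldehyde, or the aldehyde may add to the wrong butenolide face. Fallback: replace the in situ organochromium by an isolable allylboronate that cyclises thermally. Setting out from 19, Pd2(dba)3-catalysed borylation of the allylic bromide with bis(pinacolato)diboron (THF, rt; the zerovalent palladium π-allyl is borylated at the unhindered terminus) should give [(2S,3R)-2-(2-hydroxyethyl)-3-{(3E)-3-methyl-4-[(2R)-5-oxo-4-[(4,4,5,5-tetramethyl-1,3,2-dioxaborolan-2-yl)methyl]-2,5-dihydrofuran-2-yl]but-3-en-1-yl}oxiran-2-yl]methyl acetate F1. Dess–Martin oxidation (NaHCO3, CH2Cl2, 0 °C) should give the corresponding 2-(2-oxoethyl) boronate aldehyde F2. Heating F2 in dilute toluene (80 °C) lets the allylboronate add to the aldehyde through the same closed chair, without redox metal or Lewis acidic salts; aqueous hydrolysis of the borate ester rejoins the route at 22.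

Step 17 (inverting esterification). SN2 displacement at the hindered ring carbinol may be slow, so that E2 elimination of the alkoxyphosphonium ion or acyl transfer with retention takes over. Fallback: redox inversion followed by acylation with retention. From 22, Dess–Martin oxidation should give (1R,6R,7S,10S)-14-acetoxy-1,10-epoxy-8-oxogermacra-4E,11(13)-dien-12,6-olide F3. Luche reduction (NaBH4, CeCl3·7H2O, MeOH, −78 °C; 1,2-selective, so the methylene lactone is spared) should deliver hydride to the α-face, away from C14 and the C7–C11 bond, and give (1R,6R,7R,8R,10S)-14-acetoxy-1,10-epoxy-8β-hydroxygermacra-4E,11(13)-dien-12,6-olide F4. Methacrylic anhydride, Et3N and DMAP (CH2Cl2, 0 °C) then give 24.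

Step 11 (asymmetric vinylation). Facial selectivity of vinyl transfer to the β,β-disubstituted enal may be poor, or uncatalysed background addition may erode it, giving a C6 epimer mixture. Fallback: asymmetric alkynylation followed by semi-hydrogenation. From 14, ZnMe2/ProPhenol-catalysed addition of ethynyltrimethylsilane, with the ligand antipode that delivers the alkynyl group to the Si face, should give [(2S,3R)-2-{2-[(tert-butyldimethylsilyl)oxy]ethyl}-3-[(3E,5R)-5-hydroxy-3-methyl-7-(trimethylsilyl)hept-3-en-6-yn-1-yl]oxiran-2-yl]methyl acetate F5. Bu4NF buffered with AcOH (THF, −20 °C) should cleave only the C–Si bond and give [(2S,3R)-2-{2-[(tert-butyldimethylsilyl)oxy]ethyl}-3-[(3E,5R)-5-hydroxy-3-methylhept-3-en-6-yn-1-yl]oxiran-2-yl]methyl acetate F6. Semi-hydrogenation (H2, Pd/CaCO3 poisoned with Pb(OAc)2, quinoline, EtOAc) returns to 15.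

**Further compounds**
F1 | step 16 | [(2S,3R)-2-(2-hydroxyethyl)-3-{(3E)-3-methyl-4-[(2R)-5-oxo-4-[(4,4,5,5-tetramethyl-1,3,2-dioxaborolan-2-yl)methyl]-2,5-dihydrofuran-2-yl]but-3-en-1-yl}oxiran-2-yl]methyl acetate | OCC[C@@]1(COC(C)=O)O[C@@H]1CC/C(C)=C/[C@H]1OC(=O)C(CB2OC(C)(C)C(C)(C)O2)=C1
F2 | step 16 | [(2S,3R)-3-{(3E)-3-methyl-4-[(2R)-5-oxo-4-[(4,4,5,5-tetramethyl-1,3,2-dioxaborolan-2-yl)methyl]-2,5-dihydrofuran-2-yl]but-3-en-1-yl}-2-(2-oxoethyl)oxiran-2-yl]methyl acetate | O=CC[C@@]1(COC(C)=O)O[C@@H]1CC/C(C)=C/[C@H]1OC(=O)C(CB2OC(C)(C)C(C)(C)O2)=C1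
F3 | step 17 | (1R,6R,7S,10S)-14-acetoxy-1,10-epoxy-8-oxogermacra-4E,11(13)-dien-12,6-olide | O=C1C[C@@]2(COC(C)=O)O[C@@H]2CC/C(C)=C/[C@H]2OC(=O)C(=C)[C@@H]21
F4 | step 17 | (1R,6R,7R,8R,10S)-14-acetoxy-1,10-epoxy-8β-hydroxygermacra-4E,11(13)-dien-12,6-olide | O[C@@H]1C[C@@]2(COC(C)=O)O[C@@H]2CC/C(C)=C/[C@H]2OC(=O)C(=C)[C@@H]21
F5 | step 11 | [(2S,3R)-2-{2-[(tert-butyldimethylsilyl)oxy]ethyl}-3-[(3E,5R)-5-hydroxy-3-methyl-7-(trimethylsilyl)hept-3-en-6-yn-1-yl]oxiran-2-yl]methyl acetate | CC(C)(C)[Si](C)(C)OCC[C@@]1(COC(C)=O)O[C@@H]1CC/C(C)=C/[C@H](C#C[Si](C)(C)C)O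
F6 | step 11 | [(2S,3R)-2-{2-[(tert-butyldimethylsilyl)oxy]ethyl}-3-[(3E,5R)-5-hydroxy-3-methylhept-3-en-6-yn-1-yl]oxiran-2-yl]methyl acetate | CC(C)(C)[Si](C)(C)OCC[C@@]1(COC(C)=O)O[C@@H]1CC/C(C)=C/[C@H](C#C)O
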